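## Retrosynthetic overview

1. Target 18 comes from its 2',4'-bis-MOM ether by acetal cleavage. Rings A and B are bought as arenes. Ring C (the dihydropyran) is the only ring that is built, and it is built last.
2. Ring C is closed in one flask from a ring-A aryl chloromethyl ether (O1–C2 already in place) and the chiral enamine of the ring-B arylacetaldehyde (C3=C4). Enamine alkylation makes C2–C3, phenol Mannich closure makes C4–C4a, and the amine on C4 is then removed reductively.
3. Enabling feature: ring A is a formylphloroglucinol. C4a lies ortho to O1, ortho to 5-OMe and para to 7-OH, and it is the only free carbon beside O1 because C8 carries CHO. O1–C2H2 is a latent aryloxymethyl cation. The para 7-OH later expels the C4 amine as a quinone methide, so C4 ends as CH2.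
4. The ring-A piece comes from C2v-symmetric 2,6-dihydroxy-4-methoxybenzaldehyde, made from 2,4,6-trihydroxybenzaldehyde. Either hydroxyl may be alkylated, and the formyl group is carried from the start.
5. The ring-B piece comes from 4-bromoresorcinol. Br/Li exchange with ethylene oxide brings in C3–C4, and lithiation between the two OMOM groups brings in the prenyl group.

Key step: step 9

Remark: isoflavan numbering is used (O1, C2, C3, C4, C4a, C5–C8, C8a; ring B primed), and the stereodescriptor of the target SMILES is read as 3R.

## Route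

Step 1
Reactants: 1 4-bromoresorcinol
Product: 2 1-bromo-2,4-bis(methoxymethoxy)benzene
Conditions: NaH (2.4 equiv), DMF, 0 °C; MOMCl (2.4 equiv), 0 °C to rt
Reagents that add atoms: chloromethyl methyl ether, COCCl
Why: Williamson O-alkylation of both phenoxides installs MOM groups that mask the phenols, later direct the lithiation, and tolerate base, enamine chemistry and acetic acid.

Step 2
Reactants: 2 1-bromo-2,4-bis(methoxymethoxy)benzene
Product: 4 2-[2,4-bis(methoxymethoxy)phenyl]ethanol, via aryllithium 3 (not isolated)
Conditions: nBuLi (1.05 equiv), THF, −78 °C; ethylene oxide (THF solution, 3 equiv), −78 °C to rt; H2O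
Reagents that add atoms: ethylene oxide, C1CO1
Why: Bromine–lithium exchange fixes the metalation site at C1' faster than any deprotonation, and epoxide opening by the aryllithium brings in the two carbons that become C3 and C4.

Step 3
Reactants: 4 2-[2,4-bis(methoxymethoxy)phenyl]ethanol
Product: 6 2-[2,4-bis(methoxymethoxy)-3-(3-methylbut-2-enyl)phenyl]ethanol, via dilithio species 5 (not isolated)
Conditions: nBuLi (2.2 equiv), THF, 0 °C to rt; prenyl bromide (1.1 equiv), −78 °C to rt; H2O
Reagents that add atoms: prenyl bromide, CC(C)=CCBr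
Why: In this directed ortho-metalation the alkoxide forms first, the second equivalent of base removes the proton flanked by both OMOM groups, and the aryllithium is alkylated at the primary carbon of prenyl bromide faster than the lithium alkoxide.

Step 4
Reactants: 6 2-[2,4-bis(methoxymethoxy)-3-(3-methylbut-2-enyl)phenyl]ethanol
Product: 7 2-[2,4-bis(methoxymethoxy)-3-(3-methylbut-2-enyl)phenyl]acetaldehyde
Conditions: Dess–Martin periodinane (1.2 equiv), CH2Cl2, 0 °C to rt
Reagents that add atoms: none
Why: The Dess–Martin oxidation stops at the aldehyde under nearly neutral conditions that leave the MOM ethers and the prenyl alkene untouched.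

Step 5
Reactants: 7 2-[2,4-bis(methoxymethoxy)-3-(3-methylbut-2-enyl)phenyl]acetaldehyde; 8 (S)-2-(methoxydiphenylmethyl)pyrrolidine
Product: 9 (S)-1-{(E)-2-[2,4-bis(methoxymethoxy)-3-(3-methylbut-2-enyl)phenyl]ethenyl}-2-(methoxydiphenylmethyl)pyrrolidine
Conditions: 4 Å molecular sieves, CH2Cl2, rt; filter, concentrate, use at once
Reagents that add atoms: none
Why: In this enamine condensation, conjugation with ring B drives the equilibrium to the enamine, allylic strain makes it E and s-trans, and the stereocentre comes with purchased 8.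

Step 6
Reactants: 10 2,4,6-trihydroxybenzaldehyde
Product: 11 2,6-dihydroxy-4-methoxybenzaldehyde
Conditions: Me2SO4 (1.0 equiv), K2CO3 (1.0 equiv), acetone, rt
Reagents that add atoms: dimethyl sulfate, COS(=O)(=O)OC
Why: The 4-OH is the most acidic hydroxyl and the only one not hydrogen-bonded to the formyl group, so one equivalent of a hard methylating agent should etherify it (Williamson ether synthesis) and give the symmetric 11.

Step 7
Reactants: 11 2,6-dihydroxy-4-methoxybenzaldehyde
Product: 12 2-hydroxy-4-methoxy-6-[(methylsulfanyl)methoxy]benzaldehyde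
Conditions: MeSCH2Cl (1.05 equiv), K2CO3 (1.1 equiv), DMF, 0 °C to rt
Reagents that add atoms: chloromethyl methyl sulfide, CSCCl
Why: The two hydroxyls of 11 are equivalent, so this Williamson alkylation raises no regiochemical question, and the remaining OH is then locked in a hydrogen bond to CHO, which favours the mono ether.

Step 8
Reactants: 12 2-hydroxy-4-methoxy-6-[(methylsulfanyl)methoxy]benzaldehyde
Product: 13 2-(chloromethoxy)-6-hydroxy-4-methoxybenzaldehyde
Conditions: SO2Cl2 (1.0 equiv), CH2Cl2, −78 to −20 °C; cyclohexene (1.5 equiv); concentrate, use crude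
Reagents that add atoms: sulfuryl chloride, O=S(=O)(Cl)Cl
Why: In this chlorinolysis of an O,S-acetal, sulfur is chlorinated far faster than the formyl-deactivated ring, the chlorosulfonium ion collapses to the α-chloro ether, and cyclohexene traps the sulfenyl chloride by addition.

Step 9
Reactants: 9 (S)-1-{(E)-2-[2,4-bis(methoxymethoxy)-3-(3-methylbut-2-enyl)phenyl]ethenyl}-2-(methoxydiphenylmethyl)pyrrolidine; 13 2-(chloromethoxy)-6-hydroxy-4-methoxybenzaldehyde
Product: 17 (3R)-7-hydroxy-5-methoxy-2',4'-bis(methoxymethoxy)-3'-(3-methylbut-2-enyl)isoflavan-8-carbaldehyde, via iminium chloride 14 (not isolated), via aminoisoflavan hydrochloride 15 (not isolated), via para-quinone methide 16 (not isolated)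
Conditions: 13 (1.1 equiv), 4 Å molecular sieves, CH2Cl2, −40 °C to rt; then Hantzsch ester (diethyl 2,6-dimethyl-1,4-dihydropyridine-3,5-dicarboxylate, 2 equiv), NaOAc (1.5 equiv), AcOH (5 equiv), 35 °C, same flask
Reagents that add atoms: none
Why: Proposed new method: the E-configured, s-trans enamine 9 attacks the α-chloro ether carbon of 13 with its β-carbon (Stork-type alkoxymethylation, forms C2–C3), and the α-aryl iminium ion 14 is then attacked at C4 by C4a of ring A (intramolecular phenol Mannich reaction, forms C4–C4a), so the pair behaves as a stepwise formal [4+2] of the four-atom unit C2–O1–C8a–C4a with the C3=C4 enamine bond. The closest known reaction types are the Lewis-acid oxa-Povarov annulation of aryl oxocarbenium ions with alkenes, the Povarov-type annulation of N-aryl-N-(halomethyl)amines with enamines and the enantioselective α-aminomethylation of aldehydes through diarylprolinol ether enamines; what is new is the union of an aryl chloromethyl ether with a preformed chiral enamine. Ring C closes in the 6-(enolendo)-exo-trig mode, with the C8a=C4a bond of the phenol inside and the C=N bond outside the new ring. C3 is set in the first bond formation by the auxiliary: the CPh2OMe group of the (S)-pyrrolidine covers one face of the enamine, 13 adds to the open face, and that face corresponds to 3R in 17 and 18 (the descriptor reads 3S in 14 and 15 only because C4 then outranks the aryl group), while the C4 centre of 15 is of no consequence because it is erased. In the second stage, acetate-buffered loss of the protonated amine, pushed by the para 7-OH, should give para-quinone methide 16, which takes up hydride from the Hantzsch ester at C4 (1,6-reduction) and rearomatises to 17 with release of 8. The step needs site selectivity on ring A (C8 is blocked by CHO, so C4a is the only free carbon next to O1), chemoselectivity (the enamine is by far the best nucleophile present, the prenyl alkene and MOM ethers see no Lewis acid, and the hydrogen-bonded, donor-conjugated 8-CHO is a poor acceptor for both the enamine and the Hantzsch ester) and ring closure that is fast relative to deprotonation of 14 at C3, which the threefold oxygen activation of C4a should secure.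

Step 10
Reactants: 17 (3R)-7-hydroxy-5-methoxy-2',4'-bis(methoxymethoxy)-3'-(3-methylbut-2-enyl)isoflavan-8-carbaldehyde
Product: 18 (3R)-7,2',4'-trihydroxy-5-methoxy-3'-(3-methylbut-2-enyl)isoflavan-8-carbaldehyde (CNP0399843.1)
Conditions: HCl (cat., aq. 2 M), MeOH, rt to 40 °C, short reaction time
Reagents that add atoms: none
Why: Acid-catalysed acetal exchange with methanol frees both phenols and carries formaldehyde off as its dimethyl acetal, and C3 is neither acidic nor ionisable, so its configuration is retained.

## Compound list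

1 | 4-bromoresorcinol | Oc1ccc(Br)c(O)c1 | starting material
2 | 1-bromo-2,4-bis(methoxymethoxy)benzene | COCOc1ccc(Br)c(OCOC)c1 | intermediate
3 | [2,4-bis(methoxymethoxy)phenyl]lithium | COCOc1ccc([Li])c(OCOC)c1 | intermediate
4 | 2-[2,4-bis(methoxymethoxy)phenyl]ethanol | COCOc1ccc(CCO)c(OCOC)c1 | intermediate
5 | lithium 2-[3-lithio-2,4-bis(methoxymethoxy)phenyl]ethoxide | COCOc1ccc(CCO[Li])c(OCOC)c1[Li] | intermediate
6 | 2-[2,4-bis(methoxymethoxy)-3-(3-methylbut-2-enyl)phenyl]ethanol | COCOc1ccc(CCO)c(OCOC)c1CC=C(C)C | intermediate
7 | 2-[2,4-bis(methoxymethoxy)-3-(3-methylbut-2-enyl)phenyl]acetaldehyde | COCOc1ccc(CC=O)c(OCOC)c1CC=C(C)C | intermediate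
8 | (S)-2-(methoxydiphenylmethyl)pyrrolidine | COC(c1ccccc1)(c1ccccc1)[C@@H]1CCCN1 | starting material
9 | (S,E)-enamine of 7 and 8 | COC(c1ccccc1)(c1ccccc1)[C@@H]1CCCN1/C=C/c1ccc(OCOC)c(CC=C(C)C)c1OCOC | intermediate
10 | 2,4,6-trihydroxybenzaldehyde | O=Cc1c(O)cc(O)cc1O | starting material
11 | 2,6-dihydroxy-4-methoxybenzaldehyde | COc1cc(O)c(C=O)c(O)c1 | intermediate
12 | 2-hydroxy-4-methoxy-6-[(methylsulfanyl)methoxy]benzaldehyde | COc1cc(O)c(C=O)c(OCSC)c1 | intermediate
13 | 2-(chloromethoxy)-6-hydroxy-4-methoxybenzaldehyde | COc1cc(O)c(C=O)c(OCCl)c1 | intermediate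
14 | iminium chloride, (S) at the future C3 and (S) at the pyrrolidine carbon: 1-[3-(2-formyl-3-hydroxy-5-methoxyphenoxy)-2-arylpropylidene]-2-(methoxydiphenylmethyl)pyrrolidinium chloride | COc1cc(O)c(C=O)c(OC[C@H](C=[N+]2CCC[C@H]2C(OC)(c2ccccc2)c2ccccc2)c2ccc(OCOC)c(CC=C(C)C)c2OCOC)c1.[Cl-] | intermediate
15 | (3S,4S)-4-[(S)-2-(methoxydiphenylmethyl)pyrrolidin-1-yl] derivative of 17, hydrochloride (3,4-trans drawn; a C4 epimer would converge) | COc1cc(O)c(C=O)c2c1[C@@H](N1CCC[C@H]1C(OC)(c1ccccc1)c1ccccc1)[C@H](c1ccc(OCOC)c(CC=C(C)C)c1OCOC)CO2.Cl | intermediate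
16 | (3R)-3-aryl-5-methoxy-7-oxo-3,7-dihydro-2H-chromene-8-carbaldehyde (para-quinone methide, C4=C4a) | COC1=CC(=O)C(C=O)=C2OC[C@@H](c3ccc(OCOC)c(CC=C(C)C)c3OCOC)C=C12 | intermediate
17 | (3R)-7-hydroxy-5-methoxy-2',4'-bis(methoxymethoxy)-3'-(3-methylbut-2-enyl)isoflavan-8-carbaldehyde | COc1cc(O)c(C=O)c2c1C[C@H](c1ccc(OCOC)c(CC=C(C)C)c1OCOC)CO2 | intermediate
18 | (3R)-7,2',4'-trihydroxy-5-methoxy-3'-(3-methylbut-2-enyl)isoflavan-8-carbaldehyde | COc1cc(O)c(C=O)c2c1C[C@H](c1ccc(O)c(CC=C(C)C)c1O)CO2 | target

## Step count and risks

Total step count: 10. Longest linear sequence: 7 (steps 1, 2, 3, 4, 5, 9, 10).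

### Steps most likely to fail

**Step 9.**
What may go wrong:
- Configuration at C3 may be lost through deprotonation of the iminium ion, or through β-elimination of the aryloxide, before ring closure.
- The acidic phenol may protonate the enamine, or the enamine may be N-alkylated.
- Ring closure may be slow against the bulky amine and the peri 5-OMe.
- The quinone methide may tautomerise to the isoflav-3-ene instead of being reduced.

The fallback uses known reactions only, sets out from 7 and 11, and comes back at 17. Organocatalytic α-methylenation of 7 (aq. HCHO, pyrrolidine/propionic acid, iPrOH) gives the 2-arylacrolein F1. Luche reduction (NaBH4, CeCl3·7H2O, MeOH) gives the allylic alcohol F2. Hydroboration with 9-BBN, which prefers the 1,1-disubstituted alkene over the trisubstituted one, followed by NaBO3 oxidation, gives the prochiral 2-arylpropane-1,3-diol F3. Lipase-catalysed desymmetrisation with vinyl acetate (or hydrolysis of the diacetate, if the opposite sense is delivered) sets the stereocentre in the (R)-monoacetate F4. Mitsunobu etherification of one of the two equivalent hydroxyls of 11 (PPh3, DIAD, THF) gives the aryl ether acetate F5. Methanolysis (K2CO3, MeOH) gives the primary alcohol F6, and Appel iodination (I2, PPh3, imidazole) gives the iodide F7. Intramolecular C-alkylation of the 7-phenolate at its para carbon C4a (Cs2CO3, CF3CH2OH or DMF, high dilution, 6-exo-tet) then closes ring C to 17. In this sequence the stereocentre never stands next to a carbonyl or iminium group.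

**Step 8.**
What may go wrong:
- The electron-rich ring may be chlorinated or sulfenylated.
- The α-chloro ether may hydrolyse or self-condense during concentration and transfer.

The fallback sets out from 12 and comes back at 16. S-Methylation of 12 with MeOTf (1.0 equiv, CH2Cl2, −40 °C) gives the aryloxymethyl dimethylsulfonium triflate F8 in the flask. Enamine 9 is added and displaces dimethyl sulfide at the O–CH2 carbon to give the iminium triflate F9, which closes to the aminoisoflavan triflate salt F10. The buffered Hantzsch ester stage of step 9 then leads through 16 to 17. No chlorinating agent touches ring A, and the electrophile is never handled.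

**Step 10.**
What may go wrong:
- Acid may induce addition of the freed 2'- or 4'-OH to the prenyl double bond (dimethylchroman formation) before both acetals are cleaved.

The fallback sets out from 17 and comes back at 18. Treatment with Et3SiOTf and 2,2'-bipyridyl (MeCN, 0 °C) exchanges the aromatic MOM ethers for silyl ethers through bipyridinium salts without free Brønsted acid. It also silylates the 7-OH, giving the tris(triethylsilyl) ether F11. Buffered fluoride (Bu4NF/AcOH, THF, 0 °C) then releases 18, so deprotection becomes a fluoride-triggered Si–O cleavage instead of a protic acetal solvolysis.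

## Further compounds

F1 | step 9 | 2-[2,4-bis(methoxymethoxy)-3-(3-methylbut-2-enyl)phenyl]prop-2-enal | C=C(C=O)c1ccc(OCOC)c(CC=C(C)C)c1OCOC
F2 | step 9 | 2-[2,4-bis(methoxymethoxy)-3-(3-methylbut-2-enyl)phenyl]prop-2-en-1-ol | C=C(CO)c1ccc(OCOC)c(CC=C(C)C)c1OCOC
F3 | step 9 | 2-[2,4-bis(methoxymethoxy)-3-(3-methylbut-2-enyl)phenyl]propane-1,3-diol | OCC(CO)c1ccc(OCOC)c(CC=C(C)C)c1OCOC
F4 | step 9 | (R)-2-[2,4-bis(methoxymethoxy)-3-(3-methylbut-2-enyl)phenyl]-3-hydroxypropyl acetate | CC(=O)OC[C@H](c1ccc(OCOC)c(CC=C(C)C)c1OCOC)CO
F5 | step 9 | (R)-2-aryl-3-(2-formyl-3-hydroxy-5-methoxyphenoxy)propyl acetate | COc1cc(O)c(C=O)c(OC[C@H](COC(C)=O)c2ccc(OCOC)c(CC=C(C)C)c2OCOC)c1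
F6 | step 9 | 2-[(S)-2-aryl-3-hydroxypropoxy]-6-hydroxy-4-methoxybenzaldehyde | COc1cc(O)c(C=O)c(OC[C@H](CO)c2ccc(OCOC)c(CC=C(C)C)c2OCOC)c1
F7 | step 9 | 2-[(R)-2-aryl-3-iodopropoxy]-6-hydroxy-4-methoxybenzaldehyde | COc1cc(O)c(C=O)c(OC[C@H](CI)c2ccc(OCOC)c(CC=C(C)C)c2OCOC)c1
F8 | step 8 | [(2-formyl-3-hydroxy-5-methoxyphenoxy)methyl]dimethylsulfonium trifluoromethanesulfonate | COc1cc(O)c(C=O)c(OC[S+](C)C)c1.[O-]S(=O)(=O)C(F)(F)F
F9 | step 8 | trifluoromethanesulfonate of the iminium cation of 14 | COc1cc(O)c(C=O)c(OC[C@H](C=[N+]2CCC[C@H]2C(OC)(c2ccccc2)c2ccccc2)c2ccc(OCOC)c(CC=C(C)C)c2OCOC)c1.[O-]S(=O)(=O)C(F)(F)F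
F10 | step 8 | trifluoromethanesulfonic acid salt of the amine of 15 | COc1cc(O)c(C=O)c2c1[C@@H](N1CCC[C@H]1C(OC)(c1ccccc1)c1ccccc1)[C@H](c1ccc(OCOC)c(CC=C(C)C)c1OCOC)CO2.OS(=O)(=O)C(F)(F)F
F11 | step 10 | (3R)-5-methoxy-7,2',4'-tris(triethylsilyloxy)-3'-(3-methylbut-2-enyl)isoflavan-8-carbaldehyde | COc1cc(O[Si](CC)(CC)CC)c(C=O)c2c1C[C@H](c1ccc(O[Si](CC)(CC)CC)c(CC=C(C)C)c1O[Si](CC)(CC)CC)CO2
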